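All runs stem from a simulated flask from invented constants; noise was put on by code.

By the end of the feed the spring run had lost 31.9% of its starting complex and the dawn run 13.0%, so the flask with more incoming ligand had lost more, and I wanted that loss as a single figure that could be carried to other flasks.

in all of them: starting complex 0.40 M (fed, over 8.0 h)
- dawn: incoming ligand 1.6 equiv; run made earlier
- summer: incoming ligand 2.4 equiv; run made earlier
- spring: incoming ligand 4.9 equiv; run made earlier
- south-west: incoming ligand 1.30 equiv; time 15 h
- north: incoming ligand 2.60 equiv; time 15 h
- north-west: incoming ligand 5.20 equiv; time 15 h

| run | time / h | complex with one exchanged / % | starting complex / % | complex with two exchanged / % | complex with three exchanged / % |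
|---|---|---|---|---|---|
| dawn | 0.667 | 1.0 | 7.7 | 0.5 | 0.7 |
| dawn | 1.00 | 0 | 13.1 | 0.3 | 0 |
| dawn | 2.00 | 0.5 | 24.0 | 0.7 | 0.5 |
| dawn | 4.00 | 2.4 | 47.5 | 0.7 | 0.7 |
| dawn | 8.00 | 9.0 | 87.0 | 3.2 | 0 |
| summer | 0.667 | 0.4 | 8.4 | 0.5 | 0.4 |
| summer | 1.00 | 0.9 | 12.9 | 0.3 | 0.7 |
| summer | 2.00 | 1.8 | 23.9 | 0 | 0 |
| summer | 4.00 | 4.1 | 44.8 | 1.6 | 0.7 |
| summer | 8.00 | 12.1 | 81.4 | 5.6 | 0.7 |
| spring | 0.667 | 0.7 | 8.9 | 0 | 0.1 |
| spring | 2.00 | 2.4 | 22.0 | 0.4 | 0 |
| spring | 4.00 | 6.3 | 41.1 | 2.8 | 0.7 |
| spring | 5.00 | 8.2 | 48.3 | 5.0 | 0.7 |
| spring | 8.00 | 15.4 | 68.1 | 13.9 | 0.9 |

(standard deviation of a reading: 0.5 percentage points)

- percent here means starting complex units held: one self-condensation product counts as two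
- the numbers in the tables scatter by 0.5 percentage points (one standard deviation)
- on the list of suspects stand: complex with two exchanged + incoming ligand <-> leaving ligand + complex with three exchanged; complex with three exchanged + incoming ligand <-> leaving ligand + complex with four exchanged; 2 starting complex -> self-condensation product; starting complex + incoming ligand <-> leaving ligand + complex with one exchanged; complex with one exchanged + incoming ligand <-> leaving ligand + complex with two exchanged
- percentages count the whole charge, also what has not yet gone in

- which of these there is most of at the end, counted by the starting complex in it, south-west (complex with two exchanged / complex with three exchanged / complex with one exchanged / starting complex)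
- which of these there is most of at the end, counted by the starting complex in it, north (complex with two exchanged / complex with three exchanged / complex with one exchanged / starting complex)
- which of these there is most of at the end, counted by the starting complex in it, north-west (complex with two exchanged / complex with three exchanged / complex with one exchanged / starting complex)
- the largest of these amounts at the end, in percent of the starting complex charged, south-west
- the largest of these amounts at the end, in percent of the starting complex charged, north
- the largest of these amounts at the end, in percent of the starting complex charged, north-west

I followed one charged unit and asked how long it stood exposed as starting complex. The area under the spring curve up to the end of the feed gave 3.06 h on average. Dividing the loss by this exposure gave the clearance, the chance per hour that a unit of starting complex leaves it, a pseudo-first-order constant read at this ligand charge: 0.104 h⁻¹. The second way counted the exchanged complexes instead of the loss, and gave 0.0987 h⁻¹, somewhat lower than the first. The two parted by 1.7 percentage points of the charge, on a scatter of 1 point for that difference of readings. The count leaves out self-condensation product, which the tables do not list, whereas the loss takes it in, so I kept the loss.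

I assumed that, at this charge of starting complex, clearance goes in proportion to the equivalents of incoming ligand, so I took 0.111 h⁻¹ for north-west. A unit fed at a steady rate then survives the feed with the chance 66.4%. Counting exchanges in the spring run left 90.6% of its ligand free at the end of the feed, and I lowered the clearance to that share of its value for the remaining 7.00 h. This gave me 32.9% of starting complex in north-west, 56.9% in north and 75.3% in south-west. I did not reckon the exchanged complexes.

The forecast named starting complex at 75% for south-west, starting complex at 57% for north, and complex with two exchanged at 40% for north-west, with starting complex there at 34 per cent, and it noted: “Reverse steps can't be seen in these data”.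

The flasks ended with starting complex at 73.1% in south-west, starting complex at 58.5% in north, and starting complex at 38.5% in north-west, where complex with two exchanged held less, 31.4%.

    complex with two exchanged + incoming ligand ⇌ leaving ligand + complex with three exchanged (K = 19.0, k = 9.06 × 10⁻⁶ M⁻¹ s⁻¹)
    complex with three exchanged + incoming ligand ⇌ leaving ligand + complex with four exchanged (K = 1.60, k = 7.20 × 10⁻⁶ M⁻¹ s⁻¹)
    2 starting complex → self-condensation product (k = 2.40 × 10⁻⁶ M⁻¹ s⁻¹)
    starting complex + incoming ligand ⇌ leaving ligand + complex with one exchanged (K = 0.331, k = 1.54 × 10⁻⁵ M⁻¹ s⁻¹)
    complex with one exchanged + incoming ligand ⇌ leaving ligand + complex with two exchanged (K = 1.40, k = 4.69 × 10⁻⁵ M⁻¹ s⁻¹)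

The difference in equivalents of incoming ligand is the main reason for the starting complex of north-west: without it that flask ends at 73.1% instead of 38.5%. In north-west my clearance fell short of the flask by 5.6 points. Part of the difference is the return of leaving ligand and complex with one exchanged to starting complex and incoming ligand: without that return the same flask ends at 33.2%, and starting complex loses its lead. The neighbouring flask, north-west at the same equivalents but with 0.16 M of starting complex, held 0.0908 M of leaving ligand against 0.467 M in north-west. Its clearance, scaled down to 0.0443 h⁻¹, gives 62.5%, and that flask held 62.2%.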